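Early times come first in the runs below: a fast climb, then a flat stretch.

| flask | free monomer | initiator | remark | time |
|---|---|---|---|---|
| grey | 0.80 M | 1.6 mol% | run made earlier |  |
| green | 0.80 M | 3.6 mol% | run made earlier |  |
| violet | 1.2 M | 2.4 mol% | run made earlier |  |
| flask | 0.80 M | 2.4 mol% |  | 8.0 d |

| run | time / d | monomer in chains / % |
|---|---|---|
| grey | 0.417 | 22.5 |
| grey | 0.625 | 28.4 |
| grey | 0.833 | 31.6 |
| grey | 1.25 | 36.0 |
| grey | 2.08 | 39.4 |
| grey | 3.00 | 41.2 |
| grey | 5.00 | 42.5 |
| green | 0.250 | 31.4 |
| green | 0.833 | 52.4 |
| green | 1.25 | 56.2 |
| green | 2.08 | 57.2 |
| green | 3.00 | 57.3 |
| green | 4.00 | 57.0 |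
| green | 5.00 | 56.1 |
| violet | 0.417 | 37.5 |
| violet | 1.25 | 48.9 |
| violet | 2.00 | 49.7 |
| violet | 3.00 | 50.3 |
| violet | 5.00 | 49.2 |

(scatter of a reading: 0.5 percentage points)

- the reaction counts as stopped when no species that holds the free monomer changes by six tenths of a point or more over the second half of the time

- why nothing more happens at 8.0 d, or that something still does (it is still moving / forward and back rates have come level / no working catalyst is left / all of the free monomer has reacted)
- the monomer in chains standing at 8.0 d, as a percentage of the free monomer charged

On the first rung, the grey run reaches about half of its last reading by 0.417 d. On the next, the violet run flattens by 2.00 d, at a mean of 49.7% over its last three readings. On the last, its final fall of 1.1 percentage points compares with a scatter of 0.71 points on a difference, so this one fall shows me no drift. I expect the flask's second half of the time, from 4.00 d, to lie beyond the climb.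

A plateau that rises with loading suggests a race to me: growth on living ends, first order in free monomer, against an unseen loss of second order. Integrating, with living ends held steady, gives the plateau share Y = b·ln(1 + 1/b). I solve this for violet by iteration, putting each b back into b = Y/ln(1 + 1/b): a guess of 0.398 returns 0.396, and going round once more gives 0.395. This is my capture number, the rate of growth over the rate of loss at the charged free monomer, a selectivity factor.

At fixed loading both rates go with the square of the charge, so I take b to follow loading in proportion and not the charge. It gives 41.3% for grey and 58.6% for green, against 42.5% and 57.2% read. The flask has violet's loading, so I reckon 49.8% in chains, with free monomer consumed and the other 50.2% taken by the loss.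

The forecast says it is still moving, at 48%: “so the system is still moving”. We part on the ending and lie close on the number.

The flask gives: all of the free monomer has reacted, with 49.7% in chains.

    free monomer + initiator → living end + monomer in chains (k = 1.00 M⁻¹ h⁻¹)
    free monomer + living end → monomer in chains + living end, rate k2*[living end]*[free monomer] (k = 4.10 M⁻¹ h⁻¹)
    2 free monomer → homo dimer (k = 0.102 M⁻¹ h⁻¹)

Up to 0.800 d, the flask's initiator falls to 0.696% of its charge and living end rises to 0.0191 M, while free monomer drops to 8.90%. By 4.00 d, the flask's free monomer is down to 0.0181%, monomer in chains has gone from 41.5% to 49.6%, and homo dimer, counted by the monomer it holds, stands at 50.3%. The capture number gave 49.8% here against 49.7%. Scaled to the neighbour flask's 0.96 mol% of initiator, it becomes 0.158 and gives 31.5%, and that neighbour flask stands at 32.7% at 8.00 d.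

Readings and results are simulated for substances that don't exist.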